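**Retrosynthetic overview**

1. Feature: in cembrane numbering (C1 carries the C15–C16 lactone arm, C2–C14 complete the 14-membered carbocycle, C17 is the exocyclic methylene, C18/C19/C20 are the methyls on C4/C8/C12) C5 lies α to a C4 carbonyl and C6 is the allylic CH2 of the Z-C7=C8 unit. The carbocycle is therefore cut at C5–C6 into a C5 β-keto sulfone carbanion and a primary Z-allylic bromide, with the seven-membered C16–O–C12 lactone already in place.
2. After ring closure: removal of the C5 sulfone, methyl addition to the C4 ketone under chelation by the C3 oxygen (sets C4), methylenation at C15 (adds C17), desilylation.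
3. The ε-lactone comes from 7-exo opening of the (11S,12S)-epoxide at C12 by the C16 acid (sets C12, keeps C11); the epoxide comes from Shi epoxidation of the E-C11=C12 alkene.
4. The chain is joined at C13–C14 by alkylating a C14 gem-bis-sulfone with the C6–C13 allylic bromide made from neryl acetate; C1 is set by an iminium-catalysed Michael addition to a C16–C15=C1 enal, C3 comes from (S)-glycidol, C5 from methyl phenyl sulfone.
5. Ring order: ε-lactone first (step 14), then the 14-membered carbocycle (step 22).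

Key step: step 22

Remark: reagent 7 and the L-fructose-derived ketone of step 12 are taken as purchasable; in the bicyclic names positions 1–12 are cembrane C1–C12, 13 is the lactone oxygen, 14 is C16, 15 is C15, 16 and 17 are C14 and C13.

**Route**

Step 1
Reactants: 1 (S)-glycidol
Product: 2 (R)-2-{[(4-methoxybenzyl)oxy]methyl}oxirane
Conditions: NaH, 4-MeOC6H4CH2Cl, Bu4NI (cat.), THF/DMF, 0 °C → rt
Reagents that add atoms: 4-methoxybenzyl chloride, COc1ccc(CCl)cc1
Why: Williamson ether synthesis of the primary alkoxide; no bond at the stereocentre is made or broken (the Payne rearrangement of the glycidol alkoxide is degenerate), so the future C3 keeps the glycidol configuration and only its descriptor changes to R.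

Step 2
Reactants: 2 (R)-2-{[(4-methoxybenzyl)oxy]methyl}oxirane
Product: 3 (R)-1-[(4-methoxybenzyl)oxy]pent-4-en-2-ol
Conditions: CH2=CHMgBr, CuI (10 mol%), THF, −40 → −20 °C; aq. NH4Cl
Reagents that add atoms: vinylmagnesium bromide, C=C[Mg]Br
Why: Copper-catalysed Grignard opening of a terminal epoxide by SN2 attack at the unsubstituted CH2, which becomes C2 while the vinyl CH becomes C1; the carbinol centre (C3) is untouched.

Step 3
Reactants: 3 (R)-1-[(4-methoxybenzyl)oxy]pent-4-en-2-ol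
Product: 4 1-methoxy-4-({[(2R)-2-(methoxymethoxy)pent-4-en-1-yl]oxy}methyl)benzene
Conditions: MeOCH2Cl, i-Pr2NEt, CH2Cl2, 0 °C → rt
Reagents that add atoms: chloromethyl methyl ether, COCCl
Why: O-Alkylation of the secondary alcohol to the MOM acetal under amine base, which leaves the PMB ether and the alkene alone and protects C3–OH through to the macrocyclisation.

Step 4
Reactants: 4 1-methoxy-4-({[(2R)-2-(methoxymethoxy)pent-4-en-1-yl]oxy}methyl)benzene; 5 (E)-crotonaldehyde
Product: 6 (2E,5R)-5-(methoxymethoxy)-6-[(4-methoxybenzyl)oxy]hex-2-enal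
Conditions: 5 (5 equiv), second-generation Hoveyda–Grubbs catalyst (3 mol%), CH2Cl2, 40 °C
Reagents that add atoms: none
Why: Olefin cross-metathesis of a monosubstituted alkene with excess crotonaldehyde, which should give the conjugated E-enal (C16–C15=C1) as the thermodynamic isomer with propene as the only by-product.

Step 5
Reactants: 6 (2E,5R)-5-(methoxymethoxy)-6-[(4-methoxybenzyl)oxy]hex-2-enal; 7 1,3-benzodithiole 1,1,3,3-tetraoxide
Product: 8 (3R,5R)-5-(methoxymethoxy)-6-[(4-methoxybenzyl)oxy]-3-(1,1,3,3-tetraoxo-1,3-benzodithiol-2-yl)hexanal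
Conditions: 7 (1.2 equiv), (S)-α,α-diphenylprolinol trimethylsilyl ether (20 mol%), CH2Cl2, rt
Reagents that add atoms: none
Why: Iminium-catalysed Michael addition of the acidic cyclic gem-bis-sulfone to an enal, a combination known for this pronucleophile: in the E,s-trans iminium ion the CPh2OSiMe3 group of the (S)-catalyst shields one face, so that C14 adds to the opposite face of C1 and sets C1 (R) under catalyst control, a C1 epimer being a separable diastereomer because C3 is already fixed.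

Step 6
Reactants: 8 (3R,5R)-5-(methoxymethoxy)-6-[(4-methoxybenzyl)oxy]-3-(1,1,3,3-tetraoxo-1,3-benzodithiol-2-yl)hexanal
Product: 9 (3R,5R)-5-(methoxymethoxy)-6-[(4-methoxybenzyl)oxy]-3-(1,1,3,3-tetraoxo-1,3-benzodithiol-2-yl)hexanoic acid
Conditions: NaClO2, NaH2PO4, 2-methyl-2-butene, t-BuOH/H2O, rt
Reagents that add atoms: sodium chlorite, [Na+].[O-]Cl=O
Why: Pinnick oxidation of the aldehyde to the C16 acid with 2-methyl-2-butene as hypochlorite scavenger, conditions that spare the PMB ether, the acetal and the acidic bis-sulfone C–H.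

Step 7
Reactants: 9 (3R,5R)-5-(methoxymethoxy)-6-[(4-methoxybenzyl)oxy]-3-(1,1,3,3-tetraoxo-1,3-benzodithiol-2-yl)hexanoic acid
Product: 10 methyl (3R,5R)-5-(methoxymethoxy)-6-[(4-methoxybenzyl)oxy]-3-(1,1,3,3-tetraoxo-1,3-benzodithiol-2-yl)hexanoate
Conditions: Me3SiCHN2, toluene/MeOH, 0 °C
Reagents that add atoms: trimethylsilyldiazomethane, C[Si](C)(C)C=[N+]=[N-]
Why: Esterification of the carboxylic acid with trimethylsilyldiazomethane, which masks C16 as a methyl ester so that only C14 is deprotonated in the next carbon–carbon bond formation.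

Step 8
Reactants: 11 neryl acetate
Product: 12 (2Z,6E)-8-hydroxy-3,7-dimethylocta-2,6-dien-1-yl acetate
Conditions: SeO2 (0.1 equiv), t-BuOOH, salicylic acid (0.1 equiv), CH2Cl2, rt
Reagents that add atoms: tert-butyl hydroperoxide, CC(C)(C)OO
Why: Catalytic SeO2/t-BuOOH allylic oxidation (ene reaction then [2,3]-sigmatropic shift), which oxidises the E-methyl group of the electron-rich terminal alkene and leaves the acetate-deactivated Z-C7=C8 alkene untouched, so that C13 becomes a CH2OH group trans to C10.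

Step 9
Reactants: 12 (2Z,6E)-8-hydroxy-3,7-dimethylocta-2,6-dien-1-yl acetate
Product: 13 (2Z,6E)-8-bromo-3,7-dimethylocta-2,6-dien-1-yl acetate
Conditions: CBr4, PPh3, CH2Cl2, 0 °C
Reagents that add atoms: carbon tetrabromide, BrC(Br)(Br)Br
Why: Appel bromination of the primary allylic alcohol by SN2 at C13, which keeps the E geometry of C11=C12 and the Z geometry of C7=C8.

Step 10
Reactants: 10 methyl (3R,5R)-5-(methoxymethoxy)-6-[(4-methoxybenzyl)oxy]-3-(1,1,3,3-tetraoxo-1,3-benzodithiol-2-yl)hexanoate; 13 (2Z,6E)-8-bromo-3,7-dimethylocta-2,6-dien-1-yl acetate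
Product: 14 methyl (3R,5R)-3-{2-[(2E,6Z)-8-acetoxy-2,6-dimethylocta-2,6-dien-1-yl]-1,1,3,3-tetraoxo-1,3-benzodithiol-2-yl}-5-(methoxymethoxy)-6-[(4-methoxybenzyl)oxy]hexanoate
Conditions: Cs2CO3, Bu4NI (cat.), DMF, rt
Reagents that add atoms: none
Why: Alkylation of the sulfone-stabilised C14 carbanion with the primary allylic bromide (SN2 at C13), a reaction known for Michael adducts of this cyclic bis-sulfone; it joins the two fragments through the C13–C14 bond without touching C1, the esters or the alkene geometries.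

Step 11
Reactants: 14 methyl (3R,5R)-3-{2-[(2E,6Z)-8-acetoxy-2,6-dimethylocta-2,6-dien-1-yl]-1,1,3,3-tetraoxo-1,3-benzodithiol-2-yl}-5-(methoxymethoxy)-6-[(4-methoxybenzyl)oxy]hexanoate
Product: 15 methyl (3R,6E,10Z)-12-acetoxy-3-[(2R)-2-(methoxymethoxy)-3-[(4-methoxybenzyl)oxy]propyl]-6,10-dimethyldodeca-6,10-dienoate
Conditions: Na(Hg) (6% Na), Na2HPO4, THF/MeOH, −20 → 0 °C
Reagents that add atoms: none
Why: Reductive desulfonylation by electron transfer from sodium amalgam, which cleaves both C14–S bonds to leave C14 as CH2, the phosphate buffer keeping the medium mild enough for the acetate and the methyl ester.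

Step 12
Reactants: 15 methyl (3R,6E,10Z)-12-acetoxy-3-[(2R)-2-(methoxymethoxy)-3-[(4-methoxybenzyl)oxy]propyl]-6,10-dimethyldodeca-6,10-dienoate
Product: 16 methyl (3R,5R)-3-{2-[(2S,3S)-3-[(3Z)-5-acetoxy-3-methylpent-3-en-1-yl]-2-methyloxiran-2-yl]ethyl}-5-(methoxymethoxy)-6-[(4-methoxybenzyl)oxy]hexanoate
Conditions: L-fructose-derived Shi ketone (0.3 equiv), KHSO5 (as 2KHSO5·KHSO4·K2SO4), K2CO3, Bu4NHSO4, MeCN/CH2(OMe)2/aq. Na2B4O7 buffer (pH 10.5), 0 °C
Reagents that add atoms: potassium peroxymonosulfate, [K+].[O-]S(=O)(=O)OO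
Why: Shi asymmetric epoxidation with the chiral dioxirane formed in situ: the L-fructose-derived ketone (the D-fructose-derived one gives R,R epoxides from E-trisubstituted alkenes) should deliver oxygen to the face of the E-C11=C12 alkene that gives the 11S,12S epoxide, while the C7=C8 alkene, deactivated by its allylic acetate, reacts much more slowly.

Step 13
Reactants: 16 methyl (3R,5R)-3-{2-[(2S,3S)-3-[(3Z)-5-acetoxy-3-methylpent-3-en-1-yl]-2-methyloxiran-2-yl]ethyl}-5-(methoxymethoxy)-6-[(4-methoxybenzyl)oxy]hexanoate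
Product: 17 (3R,5R)-3-{2-[(2S,3S)-3-[(3Z)-5-hydroxy-3-methylpent-3-en-1-yl]-2-methyloxiran-2-yl]ethyl}-5-(methoxymethoxy)-6-[(4-methoxybenzyl)oxy]hexanoic acid
Conditions: LiOH, THF/MeOH/H2O, 0 °C → rt; then aq. NaH2PO4 to pH 5, 0 °C
Reagents that add atoms: lithium hydroxide, [Li+].[OH-]
Why: Saponification of the methyl ester and of the C6 acetate with hydroxide, to which the trisubstituted epoxide, the acetal and the PMB ether are inert, followed by buffered acidification to free the C16 acid.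

Step 14
Reactants: 17 (3R,5R)-3-{2-[(2S,3S)-3-[(3Z)-5-hydroxy-3-methylpent-3-en-1-yl]-2-methyloxiran-2-yl]ethyl}-5-(methoxymethoxy)-6-[(4-methoxybenzyl)oxy]hexanoic acid
Product: 18 (4R,7R)-7-[(1S,4Z)-1,6-dihydroxy-4-methylhex-4-en-1-yl]-4-[(2R)-2-(methoxymethoxy)-3-[(4-methoxybenzyl)oxy]propyl]-7-methyloxepan-2-one
Conditions: camphorsulfonic acid (10 mol%), CH2Cl2, 0 °C → rt
Reagents that add atoms: none
Why: Acid-catalysed epoxide-opening lactonisation: the C16 acid attacks the protonated epoxide at the tertiary carbon C12 in the 7-exo mode (Markovnikov, SN2-like) with inversion, which closes the ε-lactone, sets C12 (R) and leaves the epoxide oxygen as the C11 (S) hydroxyl.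

Step 15
Reactants: 18 (4R,7R)-7-[(1S,4Z)-1,6-dihydroxy-4-methylhex-4-en-1-yl]-4-[(2R)-2-(methoxymethoxy)-3-[(4-methoxybenzyl)oxy]propyl]-7-methyloxepan-2-one
Product: 19 (4R,7R)-7-[(1S,4Z)-1,6-bis[(tert-butyldimethylsilyl)oxy]-4-methylhex-4-en-1-yl]-4-[(2R)-2-(methoxymethoxy)-3-[(4-methoxybenzyl)oxy]propyl]-7-methyloxepan-2-one
Conditions: t-BuMe2SiOTf (3 equiv), 2,6-lutidine, CH2Cl2, −78 → 0 °C
Reagents that add atoms: tert-butyldimethylsilyl trifluoromethanesulfonate, CC(C)(C)[Si](C)(C)OS(=O)(=O)C(F)(F)F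
Why: Silylation of the primary allylic C6–OH and the hindered secondary C11–OH with the silyl triflate and 2,6-lutidine, conditions that do not enolise the lactone.

Step 16
Reactants: 19 (4R,7R)-7-[(1S,4Z)-1,6-bis[(tert-butyldimethylsilyl)oxy]-4-methylhex-4-en-1-yl]-4-[(2R)-2-(methoxymethoxy)-3-[(4-methoxybenzyl)oxy]propyl]-7-methyloxepan-2-one
Product: 20 (4R,7R)-7-[(1S,4Z)-1,6-bis[(tert-butyldimethylsilyl)oxy]-4-methylhex-4-en-1-yl]-4-[(2R)-3-hydroxy-2-(methoxymethoxy)propyl]-7-methyloxepan-2-one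
Conditions: DDQ, CH2Cl2/pH 7 phosphate buffer, 0 °C
Reagents that add atoms: none
Why: Oxidative cleavage of the PMB ether by DDQ (hydride abstraction, hydrolysis of the oxocarbenium ion), which frees only C4–OH and leaves the silyl ethers, the acetal, the lactone and the alkene intact.

Step 17
Reactants: 20 (4R,7R)-7-[(1S,4Z)-1,6-bis[(tert-butyldimethylsilyl)oxy]-4-methylhex-4-en-1-yl]-4-[(2R)-3-hydroxy-2-(methoxymethoxy)propyl]-7-methyloxepan-2-one
Product: 21 (2R)-3-{(4R,7R)-7-[(1S,4Z)-1,6-bis[(tert-butyldimethylsilyl)oxy]-4-methylhex-4-en-1-yl]-7-methyl-2-oxooxepan-4-yl}-2-(methoxymethoxy)propanal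
Conditions: Dess–Martin periodinane, NaHCO3, CH2Cl2, 0 °C → rt
Reagents that add atoms: none
Why: Dess–Martin oxidation of the primary alcohol to the C4 aldehyde under buffered, non-basic conditions so that the α-alkoxy centre C3 is not epimerised; the aldehyde is used at once.

Step 18
Reactants: 21 (2R)-3-{(4R,7R)-7-[(1S,4Z)-1,6-bis[(tert-butyldimethylsilyl)oxy]-4-methylhex-4-en-1-yl]-7-methyl-2-oxooxepan-4-yl}-2-(methoxymethoxy)propanal; 22 methyl phenyl sulfone
Product: 24 (4R,7R)-7-[(1S,4Z)-1,6-bis[(tert-butyldimethylsilyl)oxy]-4-methylhex-4-en-1-yl]-4-[(2R)-3-hydroxy-2-(methoxymethoxy)-4-(phenylsulfonyl)butyl]-7-methyloxepan-2-one (both C4 carbinol epimers), via lithiated methyl phenyl sulfone 23 (not isolated)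
Conditions: 22, n-BuLi, THF, −78 °C; then 21, −78 °C; aq. NH4Cl
Reagents that add atoms: none
Why: Addition of the lithiated sulfone (an α-sulfonyl carbanion) to the aldehyde at −78 °C forms the C4–C5 bond, the aldehyde reacting far faster than the lactone; the new carbinol centre is of no consequence because it is oxidised next.

Step 19
Reactants: 24 (4R,7R)-7-[(1S,4Z)-1,6-bis[(tert-butyldimethylsilyl)oxy]-4-methylhex-4-en-1-yl]-4-[(2R)-3-hydroxy-2-(methoxymethoxy)-4-(phenylsulfonyl)butyl]-7-methyloxepan-2-one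
Product: 25 (4R,7R)-7-[(1S,4Z)-1,6-bis[(tert-butyldimethylsilyl)oxy]-4-methylhex-4-en-1-yl]-4-[(2R)-2-(methoxymethoxy)-3-oxo-4-(phenylsulfonyl)butyl]-7-methyloxepan-2-one
Conditions: Dess–Martin periodinane, NaHCO3, CH2Cl2, rt
Reagents that add atoms: none
Why: Dess–Martin oxidation of the β-hydroxy sulfone to the β-keto sulfone, which makes the C5 hydrogens acidic (between C=O and SO2Ph) for the ring closure.

Step 20
Reactants: 25 (4R,7R)-7-[(1S,4Z)-1,6-bis[(tert-butyldimethylsilyl)oxy]-4-methylhex-4-en-1-yl]-4-[(2R)-2-(methoxymethoxy)-3-oxo-4-(phenylsulfonyl)butyl]-7-methyloxepan-2-one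
Product: 26 (4R,7R)-7-[(1S,4Z)-1-[(tert-butyldimethylsilyl)oxy]-6-hydroxy-4-methylhex-4-en-1-yl]-4-[(2R)-2-(methoxymethoxy)-3-oxo-4-(phenylsulfonyl)butyl]-7-methyloxepan-2-one
Conditions: HF·pyridine, pyridine, THF, 0 °C
Reagents that add atoms: none
Why: Selective fluoride-mediated desilylation: the unhindered primary allylic silyl ether at C6 is cleaved much faster than the secondary one at C11, which sits next to the quaternary C12.

Step 21
Reactants: 26 (4R,7R)-7-[(1S,4Z)-1-[(tert-butyldimethylsilyl)oxy]-6-hydroxy-4-methylhex-4-en-1-yl]-4-[(2R)-2-(methoxymethoxy)-3-oxo-4-(phenylsulfonyl)butyl]-7-methyloxepan-2-one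
Product: 27 (4R,7R)-7-[(1S,4Z)-6-bromo-1-[(tert-butyldimethylsilyl)oxy]-4-methylhex-4-en-1-yl]-4-[(2R)-2-(methoxymethoxy)-3-oxo-4-(phenylsulfonyl)butyl]-7-methyloxepan-2-one
Conditions: CBr4, PPh3, 2,6-lutidine, CH2Cl2, −20 °C
Reagents that add atoms: carbon tetrabromide, BrC(Br)(Br)Br
Why: Appel bromination (SN2 at C6 of the primary allylic alcohol) under neutral, cold conditions so that the Z geometry is kept and the acidic keto sulfone is not deprotonated before the dilution step.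

Step 22
Reactants: 27 (4R,7R)-7-[(1S,4Z)-6-bromo-1-[(tert-butyldimethylsilyl)oxy]-4-methylhex-4-en-1-yl]-4-[(2R)-2-(methoxymethoxy)-3-oxo-4-(phenylsulfonyl)butyl]-7-methyloxepan-2-one
Product: 28 (1R,3R,7Z,11S,12R)-11-[(tert-butyldimethylsilyl)oxy]-3-(methoxymethoxy)-8,12-dimethyl-5-(phenylsulfonyl)-13-oxabicyclo[10.3.2]heptadec-7-ene-4,14-dione (C5 epimers)
Conditions: Cs2CO3 (5 equiv), Bu4NI (cat.), MeCN, 50 °C, 27 added by syringe pump over 12 h to a final 0.002 M
Reagents that add atoms: none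
Why: Cs2CO3 reversibly deprotonates C5, the carbon between the C4 carbonyl and the sulfonyl group, and the doubly stabilised carbanion displaces bromide at the primary allylic carbon C6 in an intramolecular SN2 reaction that forms the C5–C6 bond. The closest known reaction type is the macrocyclisation of cembranoid chains by intramolecular alkylation of sulfone-stabilised carbanions with allylic halides. The 14-membered carbocycle is closed in the 14-exo-tet mode, and the ε-lactone is carried through unchanged. No controlled stereocentre is made: C5 forms as both epimers and loses its substituent in the next step, while C3 is shielded from epimerisation because the ketone is held as its enolate. The step needs C-alkylation at C6 over O-alkylation, over SN2′ attack at C8 and over intermolecular reaction; these should be secured by the soft carbanion and the primary bromide, by the fully substituted C8, and by slow addition at high dilution. Because no allyl–metal species intervenes the Z-C7=C8 geometry is kept, and carbonate is too weak a base to enolise or open the lactone.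

Step 23
Reactants: 28 (1R,3R,7Z,11S,12R)-11-[(tert-butyldimethylsilyl)oxy]-3-(methoxymethoxy)-8,12-dimethyl-5-(phenylsulfonyl)-13-oxabicyclo[10.3.2]heptadec-7-ene-4,14-dione
Product: 29 (1R,3R,7Z,11S,12R)-11-[(tert-butyldimethylsilyl)oxy]-3-(methoxymethoxy)-8,12-dimethyl-13-oxabicyclo[10.3.2]heptadec-7-ene-4,14-dione
Conditions: Al(Hg), THF/H2O (9:1), 0 °C → rt
Reagents that add atoms: none
Why: Reductive desulfonylation of the β-keto sulfone with aluminium amalgam (electron transfer, C5–S cleavage, protonation of the enolate), which removes the C5 epimer mixture and is mild enough for the lactone, the acetal, the silyl ether and the alkene.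

Step 24
Reactants: 29 (1R,3R,7Z,11S,12R)-11-[(tert-butyldimethylsilyl)oxy]-3-(methoxymethoxy)-8,12-dimethyl-13-oxabicyclo[10.3.2]heptadec-7-ene-4,14-dione
Product: 30 (1R,3R,7Z,11S,12R)-11-[(tert-butyldimethylsilyl)oxy]-3-hydroxy-8,12-dimethyl-13-oxabicyclo[10.3.2]heptadec-7-ene-4,14-dione
Conditions: Me2BBr, CH2Cl2, −78 °C; then aq. NaHCO3/THF
Reagents that add atoms: none
Why: Lewis acid cleavage of the MOM acetal with bromodimethylborane at −78 °C (bromide opens the boron-activated acetal and the α-bromo ether is hydrolysed on work-up); it is done at the ketone stage, where no neighbouring hydroxyl can trap the acetal carbon as a cyclic formal, and it spares the silyl ether and the lactone.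

Step 25
Reactants: 30 (1R,3R,7Z,11S,12R)-11-[(tert-butyldimethylsilyl)oxy]-3-hydroxy-8,12-dimethyl-13-oxabicyclo[10.3.2]heptadec-7-ene-4,14-dione
Product: 31 (1R,3R,4S,7Z,11S,12R)-11-[(tert-butyldimethylsilyl)oxy]-3,4-dihydroxy-4,8,12-trimethyl-13-oxabicyclo[10.3.2]heptadec-7-en-14-one
Conditions: MeMgBr (3.5 equiv), THF, −78 °C; aq. NH4Cl at −78 °C
Reagents that add atoms: methylmagnesium bromide, C[Mg]Br
Why: Chelation-controlled Grignard addition (Cram chelate model): the first equivalent makes the C3 magnesium alkoxide, which binds the C4 carbonyl in a five-membered chelate, and methyl then adds to the carbonyl face anti to C2, which sets C4 (S) and gives the 3R,4S diol, the ketone reacting far faster than the lactone at −78 °C.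

Step 26
Reactants: 31 (1R,3R,4S,7Z,11S,12R)-11-[(tert-butyldimethylsilyl)oxy]-3,4-dihydroxy-4,8,12-trimethyl-13-oxabicyclo[10.3.2]heptadec-7-en-14-one
Product: 32 (1R,3R,4S,7Z,11S,12R)-11-[(tert-butyldimethylsilyl)oxy]-4,8,12-trimethyl-3,4-bis[(triethylsilyl)oxy]-13-oxabicyclo[10.3.2]heptadec-7-en-14-one
Conditions: Et3SiOTf (3 equiv), 2,6-lutidine, CH2Cl2, −78 → 0 °C
Reagents that add atoms: triethylsilyl trifluoromethanesulfonate, CC[Si](CC)(CC)OS(=O)(=O)C(F)(F)F
Why: Silylation of the secondary C3 and tertiary C4 hydroxyls with the reactive silyl triflate, so that no alkoxide can attack the lactone carbonyl (C3–O would form a six-membered lactone) during the enolate step.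

Step 27
Reactants: 32 (1R,3R,4S,7Z,11S,12R)-11-[(tert-butyldimethylsilyl)oxy]-4,8,12-trimethyl-3,4-bis[(triethylsilyl)oxy]-13-oxabicyclo[10.3.2]heptadec-7-en-14-one
Product: 33 (1R,3R,4S,7Z,11S,12R)-11-[(tert-butyldimethylsilyl)oxy]-15-[(dimethylamino)methyl]-4,8,12-trimethyl-3,4-bis[(triethylsilyl)oxy]-13-oxabicyclo[10.3.2]heptadec-7-en-14-one (C15 epimers)
Conditions: LiN(SiMe3)2, THF, −78 °C; then CH2=NMe2+ I−, −78 → 0 °C
Reagents that add atoms: N,N-dimethylmethyleneiminium iodide (Eschenmoser's salt), C=[N+](C)C.[I-]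
Why: Mannich reaction of the lithium enolate of the lactone with Eschenmoser's salt, which attaches C17 to C15, the only enolisable position now that C4 is no longer a ketone.

Step 28
Reactants: 33 (1R,3R,4S,7Z,11S,12R)-11-[(tert-butyldimethylsilyl)oxy]-15-[(dimethylamino)methyl]-4,8,12-trimethyl-3,4-bis[(triethylsilyl)oxy]-13-oxabicyclo[10.3.2]heptadec-7-en-14-one
Product: 35 (1R,3R,4S,7Z,11S,12R)-11-[(tert-butyldimethylsilyl)oxy]-4,8,12-trimethyl-15-methylidene-3,4-bis[(triethylsilyl)oxy]-13-oxabicyclo[10.3.2]heptadec-7-en-14-one, via trimethylammonium iodide 34 (not isolated)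
Conditions: MeI, CH2Cl2/MeOH, rt; evaporate; then aq. NaHCO3, CH2Cl2, rt
Reagents that add atoms: none
Why: Quaternisation of the amine with iodomethane and E1cB (Hofmann-type) elimination of trimethylamine under mild base, which gives the exocyclic C15=C17 methylene conjugated with the lactone.

Step 29
Reactants: 35 (1R,3R,4S,7Z,11S,12R)-11-[(tert-butyldimethylsilyl)oxy]-4,8,12-trimethyl-15-methylidene-3,4-bis[(triethylsilyl)oxy]-13-oxabicyclo[10.3.2]heptadec-7-en-14-one
Product: 36 (1R,3R,4S,7Z,11S,12R)-3,4,11-trihydroxy-4,8,12-trimethyl-15-methylidene-13-oxabicyclo[10.3.2]heptadec-7-en-14-one (CNP0263298.1)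
Conditions: HF·pyridine, pyridine, THF, 0 °C → rt
Reagents that add atoms: none
Why: Fluoride-mediated cleavage of the three silyl ethers, mildly acidic conditions under which the α-methylene lactone, the tertiary alcohol and the Z-alkene should survive.

**Compound list**

1 | (S)-glycidol | OC[C@H]1CO1 | starting material
2 | (R)-2-{[(4-methoxybenzyl)oxy]methyl}oxirane | COc1ccc(COC[C@H]2CO2)cc1 | intermediate
3 | (R)-1-[(4-methoxybenzyl)oxy]pent-4-en-2-ol | COc1ccc(COC[C@H](O)CC=C)cc1 | intermediate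
4 | 1-methoxy-4-({[(2R)-2-(methoxymethoxy)pent-4-en-1-yl]oxy}methyl)benzene | COc1ccc(COC[C@H](OCOC)CC=C)cc1 | intermediate
5 | (E)-crotonaldehyde | C/C=C/C=O | starting material
6 | (2E,5R)-5-(methoxymethoxy)-6-[(4-methoxybenzyl)oxy]hex-2-enal | COc1ccc(COC[C@H](OCOC)C/C=C/C=O)cc1 | intermediate
7 | 1,3-benzodithiole 1,1,3,3-tetraoxide | O=S1(=O)CS(=O)(=O)c2ccccc12 | starting material
8 | (3R,5R)-5-(methoxymethoxy)-6-[(4-methoxybenzyl)oxy]-3-(1,1,3,3-tetraoxo-1,3-benzodithiol-2-yl)hexanal | O=CC[C@H](C1S(=O)(=O)c2ccccc2S1(=O)=O)C[C@@H](OCOC)COCc3ccc(OC)cc3 | intermediate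
9 | (3R,5R)-5-(methoxymethoxy)-6-[(4-methoxybenzyl)oxy]-3-(1,1,3,3-tetraoxo-1,3-benzodithiol-2-yl)hexanoic acid | OC(=O)C[C@H](C1S(=O)(=O)c2ccccc2S1(=O)=O)C[C@@H](OCOC)COCc3ccc(OC)cc3 | intermediate
10 | methyl (3R,5R)-5-(methoxymethoxy)-6-[(4-methoxybenzyl)oxy]-3-(1,1,3,3-tetraoxo-1,3-benzodithiol-2-yl)hexanoate | COC(=O)C[C@H](C1S(=O)(=O)c2ccccc2S1(=O)=O)C[C@@H](OCOC)COCc3ccc(OC)cc3 | intermediate
11 | neryl acetate, (2Z)-3,7-dimethylocta-2,6-dien-1-yl acetate | CC(C)=CCC/C(C)=C\COC(C)=O | starting material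
12 | (2Z,6E)-8-hydroxy-3,7-dimethylocta-2,6-dien-1-yl acetate | CC(=O)OC/C=C(/C)CC/C=C(\C)CO | intermediate
13 | (2Z,6E)-8-bromo-3,7-dimethylocta-2,6-dien-1-yl acetate | CC(=O)OC/C=C(/C)CC/C=C(\C)CBr | intermediate
14 | methyl (3R,5R)-3-{2-[(2E,6Z)-8-acetoxy-2,6-dimethylocta-2,6-dien-1-yl]-1,1,3,3-tetraoxo-1,3-benzodithiol-2-yl}-5-(methoxymethoxy)-6-[(4-methoxybenzyl)oxy]hexanoate | COC(=O)C[C@H](C1(C/C(C)=C/CC/C(C)=C\COC(C)=O)S(=O)(=O)c2ccccc2S1(=O)=O)C[C@@H](OCOC)COCc3ccc(OC)cc3 | intermediate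
15 | methyl (3R,6E,10Z)-12-acetoxy-3-[(2R)-2-(methoxymethoxy)-3-[(4-methoxybenzyl)oxy]propyl]-6,10-dimethyldodeca-6,10-dienoate | COC(=O)C[C@H](CC/C(C)=C/CC/C(C)=C\COC(C)=O)C[C@@H](OCOC)COCc1ccc(OC)cc1 | intermediate
16 | methyl (3R,5R)-3-{2-[(2S,3S)-3-[(3Z)-5-acetoxy-3-methylpent-3-en-1-yl]-2-methyloxiran-2-yl]ethyl}-5-(methoxymethoxy)-6-[(4-methoxybenzyl)oxy]hexanoate | COC(=O)C[C@H](CC[C@]1(C)O[C@H]1CC/C(C)=C\COC(C)=O)C[C@@H](OCOC)COCc2ccc(OC)cc2 | intermediate
17 | (3R,5R)-3-{2-[(2S,3S)-3-[(3Z)-5-hydroxy-3-methylpent-3-en-1-yl]-2-methyloxiran-2-yl]ethyl}-5-(methoxymethoxy)-6-[(4-methoxybenzyl)oxy]hexanoic acid | OC(=O)C[C@H](CC[C@]1(C)O[C@H]1CC/C(C)=C\CO)C[C@@H](OCOC)COCc2ccc(OC)cc2 | intermediate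
18 | (4R,7R)-7-[(1S,4Z)-1,6-dihydroxy-4-methylhex-4-en-1-yl]-4-[(2R)-2-(methoxymethoxy)-3-[(4-methoxybenzyl)oxy]propyl]-7-methyloxepan-2-one | OC/C=C(/C)CC[C@H](O)[C@@]1(C)CC[C@H](C[C@@H](OCOC)COCc2ccc(OC)cc2)CC(=O)O1 | intermediate
19 | (4R,7R)-7-[(1S,4Z)-1,6-bis[(tert-butyldimethylsilyl)oxy]-4-methylhex-4-en-1-yl]-4-[(2R)-2-(methoxymethoxy)-3-[(4-methoxybenzyl)oxy]propyl]-7-methyloxepan-2-one | CC(C)(C)[Si](C)(C)OC/C=C(/C)CC[C@H](O[Si](C)(C)C(C)(C)C)[C@@]1(C)CC[C@H](C[C@@H](OCOC)COCc2ccc(OC)cc2)CC(=O)O1 | intermediate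
20 | (4R,7R)-7-[(1S,4Z)-1,6-bis[(tert-butyldimethylsilyl)oxy]-4-methylhex-4-en-1-yl]-4-[(2R)-3-hydroxy-2-(methoxymethoxy)propyl]-7-methyloxepan-2-one | CC(C)(C)[Si](C)(C)OC/C=C(/C)CC[C@H](O[Si](C)(C)C(C)(C)C)[C@@]1(C)CC[C@H](C[C@@H](OCOC)CO)CC(=O)O1 | intermediate
21 | (2R)-3-{(4R,7R)-7-[(1S,4Z)-1,6-bis[(tert-butyldimethylsilyl)oxy]-4-methylhex-4-en-1-yl]-7-methyl-2-oxooxepan-4-yl}-2-(methoxymethoxy)propanal | CC(C)(C)[Si](C)(C)OC/C=C(/C)CC[C@H](O[Si](C)(C)C(C)(C)C)[C@@]1(C)CC[C@H](C[C@@H](OCOC)C=O)CC(=O)O1 | intermediate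
22 | methyl phenyl sulfone | CS(=O)(=O)c1ccccc1 | starting material
23 | [(phenylsulfonyl)methyl]lithium | [Li]CS(=O)(=O)c1ccccc1 | intermediate
24 | (4R,7R)-7-[(1S,4Z)-1,6-bis[(tert-butyldimethylsilyl)oxy]-4-methylhex-4-en-1-yl]-4-[(2R)-3-hydroxy-2-(methoxymethoxy)-4-(phenylsulfonyl)butyl]-7-methyloxepan-2-one (both carbinol epimers) | CC(C)(C)[Si](C)(C)OC/C=C(/C)CC[C@H](O[Si](C)(C)C(C)(C)C)[C@@]1(C)CC[C@H](C[C@@H](OCOC)C(O)CS(=O)(=O)c2ccccc2)CC(=O)O1 | intermediate
25 | (4R,7R)-7-[(1S,4Z)-1,6-bis[(tert-butyldimethylsilyl)oxy]-4-methylhex-4-en-1-yl]-4-[(2R)-2-(methoxymethoxy)-3-oxo-4-(phenylsulfonyl)butyl]-7-methyloxepan-2-one | CC(C)(C)[Si](C)(C)OC/C=C(/C)CC[C@H](O[Si](C)(C)C(C)(C)C)[C@@]1(C)CC[C@H](C[C@@H](OCOC)C(=O)CS(=O)(=O)c2ccccc2)CC(=O)O1 | intermediate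
26 | (4R,7R)-7-[(1S,4Z)-1-[(tert-butyldimethylsilyl)oxy]-6-hydroxy-4-methylhex-4-en-1-yl]-4-[(2R)-2-(methoxymethoxy)-3-oxo-4-(phenylsulfonyl)butyl]-7-methyloxepan-2-one | OC/C=C(/C)CC[C@H](O[Si](C)(C)C(C)(C)C)[C@@]1(C)CC[C@H](C[C@@H](OCOC)C(=O)CS(=O)(=O)c2ccccc2)CC(=O)O1 | intermediate
27 | (4R,7R)-7-[(1S,4Z)-6-bromo-1-[(tert-butyldimethylsilyl)oxy]-4-methylhex-4-en-1-yl]-4-[(2R)-2-(methoxymethoxy)-3-oxo-4-(phenylsulfonyl)butyl]-7-methyloxepan-2-one | BrC/C=C(/C)CC[C@H](O[Si](C)(C)C(C)(C)C)[C@@]1(C)CC[C@H](C[C@@H](OCOC)C(=O)CS(=O)(=O)c2ccccc2)CC(=O)O1 | intermediate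
28 | (1R,3R,7Z,11S,12R)-11-[(tert-butyldimethylsilyl)oxy]-3-(methoxymethoxy)-8,12-dimethyl-5-(phenylsulfonyl)-13-oxabicyclo[10.3.2]heptadec-7-ene-4,14-dione (C5 epimers) | C1C(=O)O[C@]2(C)CC[C@@H]1C[C@@H](OCOC)C(=O)C(S(=O)(=O)c3ccccc3)C/C=C(/C)CC[C@@H]2O[Si](C)(C)C(C)(C)C | intermediate
29 | (1R,3R,7Z,11S,12R)-11-[(tert-butyldimethylsilyl)oxy]-3-(methoxymethoxy)-8,12-dimethyl-13-oxabicyclo[10.3.2]heptadec-7-ene-4,14-dione | C1C(=O)O[C@]2(C)CC[C@@H]1C[C@@H](OCOC)C(=O)CC/C=C(/C)CC[C@@H]2O[Si](C)(C)C(C)(C)C | intermediate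
30 | (1R,3R,7Z,11S,12R)-11-[(tert-butyldimethylsilyl)oxy]-3-hydroxy-8,12-dimethyl-13-oxabicyclo[10.3.2]heptadec-7-ene-4,14-dione | C1C(=O)O[C@]2(C)CC[C@@H]1C[C@@H](O)C(=O)CC/C=C(/C)CC[C@@H]2O[Si](C)(C)C(C)(C)C | intermediate
31 | (1R,3R,4S,7Z,11S,12R)-11-[(tert-butyldimethylsilyl)oxy]-3,4-dihydroxy-4,8,12-trimethyl-13-oxabicyclo[10.3.2]heptadec-7-en-14-one | C1C(=O)O[C@]2(C)CC[C@@H]1C[C@@H](O)[C@@](C)(O)CC/C=C(/C)CC[C@@H]2O[Si](C)(C)C(C)(C)C | intermediate
32 | (1R,3R,4S,7Z,11S,12R)-11-[(tert-butyldimethylsilyl)oxy]-4,8,12-trimethyl-3,4-bis[(triethylsilyl)oxy]-13-oxabicyclo[10.3.2]heptadec-7-en-14-one | C1C(=O)O[C@]2(C)CC[C@@H]1C[C@@H](O[Si](CC)(CC)CC)[C@@](C)(O[Si](CC)(CC)CC)CC/C=C(/C)CC[C@@H]2O[Si](C)(C)C(C)(C)C | intermediate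
33 | (1R,3R,4S,7Z,11S,12R)-11-[(tert-butyldimethylsilyl)oxy]-15-[(dimethylamino)methyl]-4,8,12-trimethyl-3,4-bis[(triethylsilyl)oxy]-13-oxabicyclo[10.3.2]heptadec-7-en-14-one (C15 epimers) | CN(C)CC1C(=O)O[C@]2(C)CC[C@@H]1C[C@@H](O[Si](CC)(CC)CC)[C@@](C)(O[Si](CC)(CC)CC)CC/C=C(/C)CC[C@@H]2O[Si](C)(C)C(C)(C)C | intermediate
34 | N,N,N-trimethylammonium iodide of 33 | C[N+](C)(C)CC1C(=O)O[C@]2(C)CC[C@@H]1C[C@@H](O[Si](CC)(CC)CC)[C@@](C)(O[Si](CC)(CC)CC)CC/C=C(/C)CC[C@@H]2O[Si](C)(C)C(C)(C)C.[I-] | intermediate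
35 | (1R,3R,4S,7Z,11S,12R)-11-[(tert-butyldimethylsilyl)oxy]-4,8,12-trimethyl-15-methylidene-3,4-bis[(triethylsilyl)oxy]-13-oxabicyclo[10.3.2]heptadec-7-en-14-one | C=C1C(=O)O[C@]2(C)CC[C@@H]1C[C@@H](O[Si](CC)(CC)CC)[C@@](C)(O[Si](CC)(CC)CC)CC/C=C(/C)CC[C@@H]2O[Si](C)(C)C(C)(C)C | intermediate
36 | (1R,3R,4S,7Z,11S,12R)-3,4,11-trihydroxy-4,8,12-trimethyl-15-methylidene-13-oxabicyclo[10.3.2]heptadec-7-en-14-one (CNP0263298.1) | C=C1C(=O)O[C@]2(C)CC[C@@H]1C[C@@H](O)[C@@](C)(O)CC/C=C(/C)CC[C@@H]2O | target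

**Step count**

Total: 29 steps. Longest linear sequence: 27 steps (steps 1–7 and 10–29, from (S)-glycidol); steps 8–9 form the side branch from neryl acetate.

**Steps most likely to fail, with fallbacks**

1. Step 22 (macrocyclisation). Ring closure may lose to intermolecular alkylation during the slow addition, or the enolate oxygen instead of C5 may attack C6. The fallback sets out from allylic alcohol 26 and keeps the C5–C6 disconnection but changes the mechanism to a Tsuji–Trost allylic alkylation. Compound 26 is treated with ClCO2Me and pyridine in CH2Cl2 at 0 °C to give the allylic methyl carbonate F1. F1 is added slowly to Pd(PPh3)4 (10 mol%) and 1,2-bis(diphenylphosphino)ethane in THF at 65 °C. Ionisation gives a neryl-type π-allyl palladium complex and methoxide, which deprotonates C5; the carbanion should attack the unsubstituted terminus C6. The fully substituted terminus C8 resists the σ-allyl form needed for syn/anti exchange, so the Z geometry should largely hold. The route is rejoined at macrocycle 28.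

2. Step 14 (epoxide-opening lactonisation). The acid may fail to capture C12 before competing events: participation of the C3 acetal oxygen, attack of the C7=C8 alkene on the developing C12 cation, or a hydride shift to the C11 ketone. The fallback sets out from epoxy ester 16 and separates C12–O bond formation from ring closure. Catalytic HClO4 in THF/H2O at 0 °C opens the epoxide with water at the tertiary carbon with inversion to give the anti-diol F2. LiOH in THF/MeOH/H2O then gives the trihydroxy acid F3. t-BuMe2SiOTf and 2,6-lutidine at −78 °C, followed by K2CO3 in MeOH/H2O to cleave the silyl ester, give the C6,C11-bis-silyl hydroxy acid F4 with the tertiary C12–OH free. Yamaguchi lactonisation (2,4,6-trichlorobenzoyl chloride, Et3N, THF; then 4-dimethylaminopyridine, toluene, 100 °C, high dilution) closes the ε-lactone on the tertiary alcohol with retention. The route is rejoined at bis-silyl lactone 19.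

3. Step 10 (fragment union at C13–C14). C-alkylation at the crowded C14, which becomes a quaternary carbon between two sulfonyl groups and the C1 methine, may be too slow, so that bromide 13 is consumed by elimination or hydrolysis instead. The fallback sets out from allylic alcohol 12, which with ClCO2Me and pyridine gives the allylic methyl carbonate F5. F5 and bis-sulfone 10 are combined with Pd(PPh3)4 (5 mol%) in THF at rt (Tsuji–Trost allylic alkylation). The carbonate should ionise in preference to the C6 acetate, and the soft carbanion should attack the π-allyl complex at the less hindered terminus C13 from outside the metal, which is less sensitive to crowding than the SN2 transition state. The route is rejoined at compound 14.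

**Further compounds**

F1 | step 22 | (2Z,6S)-6-[(tert-butyldimethylsilyl)oxy]-6-{(2R,5R)-5-[(2R)-2-(methoxymethoxy)-3-oxo-4-(phenylsulfonyl)butyl]-2-methyl-7-oxooxepan-2-yl}-3-methylhex-2-en-1-yl methyl carbonate | COC(=O)OC/C=C(/C)CC[C@H](O[Si](C)(C)C(C)(C)C)[C@@]1(C)CC[C@H](C[C@@H](OCOC)C(=O)CS(=O)(=O)c2ccccc2)CC(=O)O1
F2 | step 14 | methyl (3R,5R)-3-[(3R,4S,7Z)-9-acetoxy-3,4-dihydroxy-3,7-dimethylnon-7-en-1-yl]-5-(methoxymethoxy)-6-[(4-methoxybenzyl)oxy]hexanoate | COC(=O)C[C@H](CC[C@@](C)(O)[C@@H](O)CC/C(C)=C\COC(C)=O)C[C@@H](OCOC)COCc1ccc(OC)cc1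
F3 | step 14 | (3R,5R)-3-[(3R,4S,7Z)-3,4,9-trihydroxy-3,7-dimethylnon-7-en-1-yl]-5-(methoxymethoxy)-6-[(4-methoxybenzyl)oxy]hexanoic acid | OC(=O)C[C@H](CC[C@@](C)(O)[C@@H](O)CC/C(C)=C\CO)C[C@@H](OCOC)COCc1ccc(OC)cc1
F4 | step 14 | (3R,5R)-3-[(3R,4S,7Z)-4,9-bis[(tert-butyldimethylsilyl)oxy]-3-hydroxy-3,7-dimethylnon-7-en-1-yl]-5-(methoxymethoxy)-6-[(4-methoxybenzyl)oxy]hexanoic acid | OC(=O)C[C@H](CC[C@@](C)(O)[C@@H](O[Si](C)(C)C(C)(C)C)CC/C(C)=C\CO[Si](C)(C)C(C)(C)C)C[C@@H](OCOC)COCc1ccc(OC)cc1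
F5 | step 10 | (2Z,6E)-8-[(methoxycarbonyl)oxy]-3,7-dimethylocta-2,6-dien-1-yl acetate | CC(=O)OC/C=C(/C)CC/C=C(\C)COC(=O)OC
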